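A small charge of reagent against a large charge of substrate gives the flask we can reckon by hand, so we start there.

the same everywhere: substrate 18 mM

| charge | reagent | capture agent | remark | time |
|---|---|---|---|---|
| Sunday's | 1.5 mM | 1.8 mM | run made earlier |  |
| Friday's | 61 mM | 1.8 mM | run made earlier |  |
| autumn | 2.50 mM | 1.80 mM |  | 3.0 d |
| dusk | 8.00 mM | 1.80 mM |  | 3.0 d |
| midnight | 25.0 mM | 1.80 mM |  | 3.0 d |
| spring | 80.0 mM | 1.80 mM |  | 3.0 d |

| run | time / h | target / % | substrate / % |
|---|---|---|---|
| Sunday's | 3.00 | 1.2 | 97.9 |
| Sunday's | 6.00 | 1.6 | 94.2 |
| Sunday's | 15.0 | 4.9 | 92.5 |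
| Sunday's | 40.0 | 6.6 | 91.6 |
| Friday's | 3.00 | 18.0 | 18.8 |
| Friday's | 6.00 | 28.2 | 6.3 |
| Friday's | 15.0 | 27.1 | 0.4 |
| Friday's | 40.0 | 25.4 | 0.2 |

(scatter of a reading: 1 percentage point)

- the numbers in the tables scatter by 1 percentage point (one standard deviation)
- candidate steps: intermediate A -> target; reagent + intermediate A -> intermediate B; capture agent + intermediate B -> trapped intermediate; target <-> isomer of the product; substrate + reagent -> intermediate A; intermediate B <-> intermediate C
- "hardly changes" means that all values lie within two and a half points (for a concentration: within two and a half percent of the largest)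

1. [target] at the end for autumn, dusk, midnight, spring, in this order
2. how that number moves from the first to the last of them (falls all the way / hardly changes / falls, then rises / rises all the way / rises, then falls)

In Sunday's run the reagent charge is 8.33% of the substrate charge, and the substrate lost by 40.0 h reads 8.40%, about the same. So in Sunday's run we take one reagent per substrate, with reagent as the limiting reagent. The last reading of Sunday's run gives 0.786 for the kept share, the fraction of target standing per fraction of substrate lost, and this value carries the scatter of its readings. In autumn the reagent charge is 13.9% of the substrate charge, so we expect a fraction left of 86.1% and target at 10.9% of the substrate charged, which is 1.96 mM.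

The forecast, by a different reckoning, gives 2 mM, 4.9 mM, 9.2 mM and 3.3 mM, a row that rises, then falls, with the words “Target then slowly drifts to its isomer, leaving about 0.87 of it”.

The flasks give 1.62 mM, 4.61 mM, 8.67 mM and 3.57 mM, a row that rises, then falls. The autumn flask ends with 86.5% of its substrate left, close to the reckoned 86.1%, and 9.02% as target, less than our 10.9%.

    intermediate A → target (k = 0.238 h⁻¹)
    reagent + intermediate A → intermediate B (k = 9.78 M⁻¹ h⁻¹)
    capture agent + intermediate B → trapped intermediate (k = 106 M⁻¹ h⁻¹)
    target ⇌ isomer of the product (K = 0.460, k = 0.0345 h⁻¹)
    substrate + reagent → intermediate A (k = 11.7 M⁻¹ h⁻¹)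
    intermediate B ⇌ intermediate C (K = 32.6, k = 0.539 h⁻¹)

In autumn the relaxation half-life of target and isomer of the product, both ways of that step together, is 0.264 d, short against the 3.0 d of the flask, and the kept share of the autumn flask ends at 0.667. In dusk, the second flask, 40.9% of the substrate is lost, which the kept share of 0.786 read on Sunday's run turns into 32.1% as target, while 25.6% stands there, a kept share of 0.626, close to that of autumn.

The readings come from a simulation from invented constants; noise was put on by code.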